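**Plan**
Retrosynthesis: the aryl–vinyl bond at C5 is cut first (Heck; this removes the whole N-(4-guanidinobutyl)acrylamide arm), then the C3 amide C–N bond, then C2–C3 and C2–O1 of the dihydrobenzofuran together.
Enabling feature: O1–C7a–C3a–C3, with the carboxyl carbon on C3, is a masked ortho-quinone methide, and C2 with its 4-oxyphenyl group is a one-carbon benzylic sulfonium ylide unit, so a [4+1] annulation builds the dihydrofuran ring.
Forward: a bromo/silyloxy arylacetate and a chiral benzylic thiolanium salt are made separately; their annulation closes the dihydrofuran ring (the only ring formed) onto the existing benzene ring; the C3 ester is then turned into the first agmatine amide, and the second agmatine unit arrives as a preformed acrylamide in the Heck coupling.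
Stereochemistry: C2 comes from the face of the ylide carbon left open by the C2-symmetric (2R,5R)-2,5-dimethylthiolane (from (2S,5S)-hexane-2,5-diol by double inversion); C3 settles trans to the C2 aryl group under thermodynamic control; the E alkene comes from the Heck reaction.
Protecting groups: a tert-butyl ester at C3, an aryl acetate and Boc groups on both guanidines are used, so that hydroxide never meets the C3 carboxyl derivative or a free 4-hydroxyphenyl group at C2, either of which invites opening of the dihydrofuran ring.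

Key step: step 7

Remark: the (2R,5R)-thiolanium salt is taken to give 2R, by analogy with the facial preference of its benzylic ylide towards aldehydes; if a trial shows the opposite sense, the (2S,5S)-salt from (2R,5R)-hexane-2,5-diol is used in the same sequence.
Remark: the bis-guanidines are handled as bis(trifluoroacetate) salts; the target is drawn as the free base.

**Route**

Step 1
Reactants: 1 2-(5-bromo-2-hydroxyphenyl)acetic acid
Product: 2 tert-butyl 2-(5-bromo-2-hydroxyphenyl)acetate
Conditions: Cl3CC(=NH)OtBu, CH2Cl2/cyclohexane, rt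
Reagents that add atoms: tert-butyl 2,2,2-trichloroacetimidate, CC(C)(C)OC(=N)C(Cl)(Cl)Cl
Why: Imidate esterification, in which the carboxylic acid protonates the trichloroacetimidate and captures the tert-butyl cation while the far less acidic phenol stays free, should give an ester that cannot lactonise to the benzofuranone and can later be removed with acid instead of hydroxide.

Step 2
Reactants: 2 tert-butyl 2-(5-bromo-2-hydroxyphenyl)acetate
Product: 3 tert-butyl 2-[5-bromo-2-(triisopropylsilyloxy)phenyl]acetate
Conditions: TIPSCl, imidazole, DMF, rt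
Reagents that add atoms: chlorotriisopropylsilane, CC(C)[Si](Cl)(C(C)C)C(C)C
Why: Imidazole-mediated silylation of a phenol is routine and installs a silyl ether that withstands the radical bromination but is released by fluoride in the key step.

Step 3
Reactants: 3 tert-butyl 2-[5-bromo-2-(triisopropylsilyloxy)phenyl]acetate
Product: 4 tert-butyl 2-bromo-2-[5-bromo-2-(triisopropylsilyloxy)phenyl]acetate (racemic)
Conditions: NBS, AIBN (cat.), PhCF3, 80 °C
Reagents that add atoms: N-bromosuccinimide, O=C1CCC(=O)N1Br
Why: Wohl–Ziegler bromination should select the one C–H bond that is both benzylic and alpha to the ester, and the new stereocentre may stay racemic because it becomes trigonal in the key step.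

Step 4
Reactants: 5 (2S,5S)-hexane-2,5-diol
Product: 6 (2S,5S)-hexane-2,5-diyl dimethanesulfonate
Conditions: MsCl, Et3N, CH2Cl2, 0 °C
Reagents that add atoms: methanesulfonyl chloride, CS(=O)(=O)Cl
Why: Sulfonylation of the two secondary alcohols takes place at oxygen, so both carbinol centres keep their S configuration.

Step 5
Reactants: 6 (2S,5S)-hexane-2,5-diyl dimethanesulfonate
Product: 8 (2R,5R)-2,5-dimethylthiolane, via sodium mesyloxy thiolate 7 (not isolated)
Conditions: Na2S·9H2O, DMSO, rt
Reagents that add atoms: sodium sulfide (Na2S·9H2O), [Na+].[Na+].[S-2]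
Why: Two successive SN2 displacements by sulfur (thioether synthesis, the second a 5-exo-tet ring closure) each invert one carbon, so the S,S-dimesylate should give the R,R-thiolane.

Step 6
Reactants: 8 (2R,5R)-2,5-dimethylthiolane; 9 4-(chloromethyl)phenyl acetate
Product: 10 (2R,5R)-1-(4-acetoxybenzyl)-2,5-dimethylthiolan-1-ium tetrafluoroborate
Conditions: AgBF4, CH2Cl2, rt, dark
Reagents that add atoms: silver tetrafluoroborate AgBF4, [Ag+].F[B-](F)(F)F
Why: S-Alkylation of a dialkyl sulfide by a benzylic chloride, pulled forward by precipitation of AgCl, gives a single sulfonium salt because the C2 axis of the sulfide makes both sulfur lone pairs equivalent and sulfur is therefore not a stereocentre.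

Step 7
Reactants: 4 tert-butyl 2-bromo-2-[5-bromo-2-(triisopropylsilyloxy)phenyl]acetate; 10 (2R,5R)-1-(4-acetoxybenzyl)-2,5-dimethylthiolan-1-ium tetrafluoroborate
Product: 15 tert-butyl (2R,3R)-2-(4-acetoxyphenyl)-5-bromo-2,3-dihydro-1-benzofuran-3-carboxylate, via cesium phenoxide 11 (not isolated), via ortho-quinone methide 12 (not isolated), via sulfonium ylide 13 (not isolated), via betaine 14 (not isolated)
Conditions: Cs2CO3, CsF, 4 Å molecular sieves, MeCN, −20 °C to rt (4 added slowly to 10 and the bases)
Reagents that add atoms: none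
Why: Proposed new method: fluoride removes the silyl group of 4, the phenoxide 11 expels bromide to give the ester-bearing ortho-quinone methide 12, the benzylic ylide 13 (from 10 and Cs2CO3) adds through carbon to the exocyclic methide carbon (C2–C3, driven by rearomatisation), and the phenoxide of betaine 14 displaces the neutral thiolane at the benzylic carbon (C2–O1); the closest known reactions are the [4+1] annulations of in situ ortho-quinone methides with carbonyl-stabilised sulfonium or ammonium ylides and the aldehyde epoxidations by benzylic ylides of C2-symmetric thiolanes, and what is untested is the ester on the methide carbon combined with absolute control by a benzylic thiolanium ylide. The dihydrofuran ring closes in the 5-exo-tet mode by SN2 with inversion at C2. C2 is controlled by the thiolane, whose two ring methyl groups leave one face of the ylide carbon open; that face bonds to C3 and the inversion on closure should turn this into 2R. C3 carries a hydrogen that is benzylic and alpha to the ester, so it equilibrates under Cs2CO3 to the trans arrangement with the C2 aryl group (3R), and the absolute configuration of both centres therefore rests on C2 alone. The step needs conjugate addition to the methide to outrun methide self-condensation, and ring closure to outrun loss of the C3 proton with expulsion of the sulfide to a stilbene; the first is secured by the slow fluoride-gated release of a strongly electrophilic methide into an excess of ylide, the second by the phenoxide being created in the same event as the C–C bond, five atoms from a good benzylic leaving group. A direct SN2 attack of 13 on the bromide 4 before desilylation would reach the same betaine after fluoride cleavage, so both pathways should converge on 15.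

Step 8
Reactants: 15 tert-butyl (2R,3R)-2-(4-acetoxyphenyl)-5-bromo-2,3-dihydro-1-benzofuran-3-carboxylate
Product: 16 (2R,3R)-2-(4-acetoxyphenyl)-5-bromo-2,3-dihydro-1-benzofuran-3-carboxylic acid
Conditions: TFA/CH2Cl2 (1:3), 0 °C to rt
Reagents that add atoms: none
Why: Acidolysis of the tert-butyl ester through the tert-butyl cation frees the C3 carboxyl group without base, so C3 is not enolised, and the acetate keeps the C2 aryl ring too electron-poor for ionisation of the benzylic C2–O1 bond.

Step 9
Reactants: 17 butane-1,4-diamine; 18 N,N'-bis(tert-butoxycarbonyl)-1H-pyrazole-1-carboxamidine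
Product: 19 N-(4-aminobutyl)-N',N''-bis(tert-butoxycarbonyl)guanidine
Conditions: CH2Cl2, rt (17 in fivefold excess)
Reagents that add atoms: none
Why: Guanylation of a primary amine by amidine transfer from the pyrazole-carboxamidine, with the diamine in excess so that only one end reacts, is a standard way to the doubly Boc-protected agmatine.

Step 10
Reactants: 16 (2R,3R)-2-(4-acetoxyphenyl)-5-bromo-2,3-dihydro-1-benzofuran-3-carboxylic acid; 19 N-(4-aminobutyl)-N',N''-bis(tert-butoxycarbonyl)guanidine
Product: 21 (2R,3R)-2-(4-acetoxyphenyl)-5-bromo-N-{4-[N',N''-bis(tert-butoxycarbonyl)guanidino]butyl}-2,3-dihydro-1-benzofuran-3-carboxamide, via benzotriazolyl ester 20 (not isolated)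
Conditions: EDC·HCl, HOBt, CH2Cl2/DMF, 0 °C; then 19 (1.1 equiv), 0 °C to rt
Reagents that add atoms: none
Why: Carbodiimide-mediated amide coupling through the benzotriazolyl ester should acylate the primary amine of 19, the only nucleophilic nitrogen present because the carbamoylated guanidine is deactivated, and because no tertiary amine is added the activated C3 carboxyl is not enolised (the trans arrangement is in any case the more stable one).

Step 11
Reactants: 19 N-(4-aminobutyl)-N',N''-bis(tert-butoxycarbonyl)guanidine
Product: 22 N-{4-[N',N''-bis(tert-butoxycarbonyl)guanidino]butyl}prop-2-enamide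
Conditions: acryloyl chloride, Et3N, CH2Cl2, −20 °C
Reagents that add atoms: acryloyl chloride, C=CC(=O)Cl
Why: N-Acylation of the primary amine by the acid chloride at low temperature is far faster than conjugate addition to the acrylamide formed or acylation of the Boc-deactivated guanidine, so the acrylamide should form cleanly.

Step 12
Reactants: 21 (2R,3R)-2-(4-acetoxyphenyl)-5-bromo-N-{4-[N',N''-bis(tert-butoxycarbonyl)guanidino]butyl}-2,3-dihydro-1-benzofuran-3-carboxamide; 22 N-{4-[N',N''-bis(tert-butoxycarbonyl)guanidino]butyl}prop-2-enamide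
Product: 23 (2R,3R)-2-(4-acetoxyphenyl)-N-{4-[N',N''-bis(tert-butoxycarbonyl)guanidino]butyl}-5-[(E)-3-({4-[N',N''-bis(tert-butoxycarbonyl)guanidino]butyl}amino)-3-oxoprop-1-en-1-yl]-2,3-dihydro-1-benzofuran-3-carboxamide
Conditions: Pd2(dba)3 (cat.), [HP(t-Bu)3]BF4 (cat.), Cy2NMe, 1,4-dioxane, rt to 50 °C (22, 1.2 equiv)
Reagents that add atoms: none
Why: In this Mizoroki–Heck reaction zerovalent palladium carrying the bulky trialkylphosphine inserts into the electron-rich aryl C–Br bond near room temperature, adds syn to the acrylamide and undergoes syn beta-hydride elimination, which should give only the E-cinnamamide, while the mild temperature and the hindered amine base leave the aryl acetate, the Boc-guanidines and C3 untouched.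

Step 13
Reactants: 23 (2R,3R)-2-(4-acetoxyphenyl)-N-{4-[N',N''-bis(tert-butoxycarbonyl)guanidino]butyl}-5-[(E)-3-({4-[N',N''-bis(tert-butoxycarbonyl)guanidino]butyl}amino)-3-oxoprop-1-en-1-yl]-2,3-dihydro-1-benzofuran-3-carboxamide
Product: 24 (2R,3R)-2-(4-acetoxyphenyl)-N-(4-guanidinobutyl)-5-{(E)-3-[(4-guanidinobutyl)amino]-3-oxoprop-1-en-1-yl}-2,3-dihydro-1-benzofuran-3-carboxamide bis(trifluoroacetate)
Conditions: TFA/CH2Cl2 (1:1), 0 °C to rt; evaporation
Reagents that add atoms: trifluoroacetic acid (counter-ion of the salt), OC(=O)C(F)(F)F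
Why: Acidolytic cleavage of the four Boc carbamates gives the bis-guanidinium salt, and the acetate still in place keeps the C2 aryl ring deactivated towards both tert-butylation and acid ionisation of the benzylic ether.

Step 14
Reactants: 24 (2R,3R)-2-(4-acetoxyphenyl)-N-(4-guanidinobutyl)-5-{(E)-3-[(4-guanidinobutyl)amino]-3-oxoprop-1-en-1-yl}-2,3-dihydro-1-benzofuran-3-carboxamide bis(trifluoroacetate)
Product: 25 the target, (2R,3R)-N-(4-guanidinobutyl)-5-{(E)-3-[(4-guanidinobutyl)amino]-3-oxoprop-1-en-1-yl}-2-(4-hydroxyphenyl)-2,3-dihydro-1-benzofuran-3-carboxamide (obtained as the bis(trifluoroacetate))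
Conditions: N2H4·H2O, MeOH, 0 °C, Ar; reversed-phase HPLC (H2O/MeCN, 0.1% TFA)
Reagents that add atoms: none
Why: Hydrazinolysis of the aryl acetate uses a strong nucleophile that is too weak a base to form the phenoxide or to touch the guanidinium ions and amides, so the 4-hydroxyphenyl group should be unveiled without the base-induced opening of the dihydrofuran ring that a 4-oxidophenyl group at C2 would invite.

**Compound list**
1 | 2-(5-bromo-2-hydroxyphenyl)acetic acid | OC(=O)Cc1cc(Br)ccc1O | starting material
2 | tert-butyl 2-(5-bromo-2-hydroxyphenyl)acetate | CC(C)(C)OC(=O)Cc1cc(Br)ccc1O | intermediate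
3 | tert-butyl 2-[5-bromo-2-(triisopropylsilyloxy)phenyl]acetate | CC(C)(C)OC(=O)Cc1cc(Br)ccc1O[Si](C(C)C)(C(C)C)C(C)C | intermediate
4 | tert-butyl 2-bromo-2-[5-bromo-2-(triisopropylsilyloxy)phenyl]acetate (racemic) | CC(C)(C)OC(=O)C(Br)c1cc(Br)ccc1O[Si](C(C)C)(C(C)C)C(C)C | intermediate
5 | (2S,5S)-hexane-2,5-diol | C[C@H](O)CC[C@H](C)O | starting material
6 | (2S,5S)-hexane-2,5-diyl dimethanesulfonate | C[C@H](OS(C)(=O)=O)CC[C@H](C)OS(C)(=O)=O | intermediate
7 | sodium (2R,5S)-5-(methanesulfonyloxy)hexane-2-thiolate | C[C@@H]([S-])CC[C@H](C)OS(C)(=O)=O.[Na+] | intermediate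
8 | (2R,5R)-2,5-dimethylthiolane | C[C@@H]1CC[C@@H](C)S1 | intermediate
9 | 4-(chloromethyl)phenyl acetate | CC(=O)Oc1ccc(CCl)cc1 | starting material
10 | (2R,5R)-1-(4-acetoxybenzyl)-2,5-dimethylthiolan-1-ium tetrafluoroborate | C[C@@H]1CC[C@@H](C)[S+]1Cc1ccc(OC(C)=O)cc1.F[B-](F)(F)F | intermediate
11 | cesium 4-bromo-2-(1-bromo-2-tert-butoxy-2-oxoethyl)phenolate | CC(C)(C)OC(=O)C(Br)c1cc(Br)ccc1[O-].[Cs+] | intermediate
12 | tert-butyl 2-(3-bromo-6-oxocyclohexa-2,4-dien-1-ylidene)acetate (ortho-quinone methide) | CC(C)(C)OC(=O)C=C1C=C(Br)C=CC1=O | intermediate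
13 | (4-acetoxyphenyl)[(2R,5R)-2,5-dimethylthiolan-1-ium-1-yl]methanide (sulfonium ylide) | C[C@@H]1CC[C@@H](C)[S+]1[CH-]c1ccc(OC(C)=O)cc1 | intermediate
14 | tert-butyl (2S,3S)-3-(4-acetoxyphenyl)-2-(5-bromo-2-oxidophenyl)-3-[(2R,5R)-2,5-dimethylthiolan-1-ium-1-yl]propanoate (betaine; the diastereomer that closes to 15) | CC(C)(C)OC(=O)[C@H](c1cc(Br)ccc1[O-])[C@@H](c1ccc(OC(C)=O)cc1)[S+]1[C@H](C)CC[C@H]1C | intermediate
15 | tert-butyl (2R,3R)-2-(4-acetoxyphenyl)-5-bromo-2,3-dihydro-1-benzofuran-3-carboxylate (trans) | Brc1ccc2c(c1)[C@@H](C(=O)OC(C)(C)C)[C@H](c1ccc(OC(C)=O)cc1)O2 | intermediate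
16 | (2R,3R)-2-(4-acetoxyphenyl)-5-bromo-2,3-dihydro-1-benzofuran-3-carboxylic acid | Brc1ccc2c(c1)[C@@H](C(O)=O)[C@H](c1ccc(OC(C)=O)cc1)O2 | intermediate
17 | butane-1,4-diamine | NCCCCN | starting material
18 | N,N'-bis(tert-butoxycarbonyl)-1H-pyrazole-1-carboxamidine | CC(C)(C)OC(=O)NC(=NC(=O)OC(C)(C)C)n1cccn1 | starting material
19 | N-(4-aminobutyl)-N',N''-bis(tert-butoxycarbonyl)guanidine | NCCCCNC(=NC(=O)OC(C)(C)C)NC(=O)OC(C)(C)C | intermediate
20 | benzotriazol-1-yl (2R,3R)-2-(4-acetoxyphenyl)-5-bromo-2,3-dihydro-1-benzofuran-3-carboxylate | Brc1ccc2c(c1)[C@@H](C(=O)On1nnc3ccccc31)[C@H](c1ccc(OC(C)=O)cc1)O2 | intermediate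
21 | (2R,3R)-2-(4-acetoxyphenyl)-5-bromo-N-{4-[N',N''-bis(tert-butoxycarbonyl)guanidino]butyl}-2,3-dihydro-1-benzofuran-3-carboxamide | Brc1ccc2c(c1)[C@@H](C(=O)NCCCCNC(=NC(=O)OC(C)(C)C)NC(=O)OC(C)(C)C)[C@H](c1ccc(OC(C)=O)cc1)O2 | intermediate
22 | N-{4-[N',N''-bis(tert-butoxycarbonyl)guanidino]butyl}prop-2-enamide | C=CC(=O)NCCCCNC(=NC(=O)OC(C)(C)C)NC(=O)OC(C)(C)C | intermediate
23 | (2R,3R)-2-(4-acetoxyphenyl)-N-{4-[N',N''-bis(tert-butoxycarbonyl)guanidino]butyl}-5-[(E)-3-({4-[N',N''-bis(tert-butoxycarbonyl)guanidino]butyl}amino)-3-oxoprop-1-en-1-yl]-2,3-dihydro-1-benzofuran-3-carboxamide | CC(C)(C)OC(=O)NC(=NC(=O)OC(C)(C)C)NCCCCNC(=O)/C=C/c1ccc2c(c1)[C@@H](C(=O)NCCCCNC(=NC(=O)OC(C)(C)C)NC(=O)OC(C)(C)C)[C@H](c1ccc(OC(C)=O)cc1)O2 | intermediate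
24 | (2R,3R)-2-(4-acetoxyphenyl)-N-(4-guanidinobutyl)-5-{(E)-3-[(4-guanidinobutyl)amino]-3-oxoprop-1-en-1-yl}-2,3-dihydro-1-benzofuran-3-carboxamide bis(trifluoroacetate) | NC(N)=NCCCCNC(=O)/C=C/c1ccc2c(c1)[C@@H](C(=O)NCCCCN=C(N)N)[C@H](c1ccc(OC(C)=O)cc1)O2.OC(=O)C(F)(F)F.OC(=O)C(F)(F)F | intermediate
25 | (2R,3R)-N-(4-guanidinobutyl)-5-{(E)-3-[(4-guanidinobutyl)amino]-3-oxoprop-1-en-1-yl}-2-(4-hydroxyphenyl)-2,3-dihydro-1-benzofuran-3-carboxamide | NC(N)=NCCCCNC(=O)/C=C/c1ccc2c(c1)[C@@H](C(=O)NCCCCN=C(N)N)[C@H](c1ccc(O)cc1)O2 | target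

**Step count and risks**
Total step count: 14. Longest linear sequence: 9 steps (steps 1, 2, 3, 7, 8, 10, 12, 13, 14; the branch through steps 4, 5, 6 is equally long).

Most likely to fail, step 7 (the new method). The transient methide may condense with itself or with its own precursor faster than it meets the ylide. Facial selection at the ylide carbon may be eroded. The acetate may be lost under fluoride and carbonate, which would let the sulfonium salt fragment. The fallback uses known carbene chemistry, sets out from 2 and 9, and comes back to the route at 15. Phenol 2 would be O-alkylated with 9 (K2CO3, NaI cat., acetone) to tert-butyl 2-{2-[(4-acetoxybenzyl)oxy]-5-bromophenyl}acetate F1. Regitz diazo transfer (4-acetamidobenzenesulfonyl azide, DBU, MeCN, 0 °C) would give tert-butyl 2-{2-[(4-acetoxybenzyl)oxy]-5-bromophenyl}-2-diazoacetate F2. Dirhodium tetrakis[N-phthaloyl-(S)-tert-leucinate], Rh2(S-PTTL)4, or its enantiomer, whichever sets 2R, in toluene at low temperature would insert the dirhodium carbene into the benzylic ether C–H bond to give the cis ester tert-butyl (2R,3S)-2-(4-acetoxyphenyl)-5-bromo-2,3-dihydro-1-benzofuran-3-carboxylate F3. Equilibration at C3 with catalytic DBU in toluene would then give the trans ester 15.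

Second, step 12. Migratory insertion of the bulky N-substituted acrylamide may be slow, the acrylamide may polymerise, the guanidine nitrogens of the two partners may tie up the palladium, and warming to force the coupling may cost Boc groups. The fallback builds the arm in two stages from a small, robust olefin; it sets out from 21 and 19 and comes back at 23. A Heck reaction of 21 with acrylic acid (Pd(OAc)2, P(o-tol)3, Et3N, MeCN, 80 °C) would give (E)-3-[(2R,3R)-2-(4-acetoxyphenyl)-3-({4-[N',N''-bis(tert-butoxycarbonyl)guanidino]butyl}carbamoyl)-2,3-dihydro-1-benzofuran-5-yl]prop-2-enoic acid F4. EDC·HCl/HOBt coupling of this unhindered cinnamic acid with one equivalent of 19 would then give 23.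

Third, step 3. The radical chain may brominate the ring or over-brominate, and the benzylic bromide may ionise during isolation. The fallback replaces the radical C–H bromination by polar bromination of a preformed enol derivative; it sets out from 3 and comes back at 4. LiN(SiMe3)2 and Me3SiCl in THF at −78 °C would give the ketene silyl acetal 1-tert-butoxy-1-(trimethylsilyloxy)-2-[5-bromo-2-(triisopropylsilyloxy)phenyl]ethene F5. N-Bromosuccinimide at −78 °C would brominate it at carbon to 4, which would then be used without chromatography.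

**Further compounds**
F1 | step 7 | tert-butyl 2-{2-[(4-acetoxybenzyl)oxy]-5-bromophenyl}acetate | CC(C)(C)OC(=O)Cc1cc(Br)ccc1OCc1ccc(OC(C)=O)cc1
F2 | step 7 | tert-butyl 2-{2-[(4-acetoxybenzyl)oxy]-5-bromophenyl}-2-diazoacetate | CC(C)(C)OC(=O)C(=[N+]=[N-])c1cc(Br)ccc1OCc1ccc(OC(C)=O)cc1
F3 | step 7 | tert-butyl (2R,3S)-2-(4-acetoxyphenyl)-5-bromo-2,3-dihydro-1-benzofuran-3-carboxylate (cis) | Brc1ccc2c(c1)[C@H](C(=O)OC(C)(C)C)[C@H](c1ccc(OC(C)=O)cc1)O2
F4 | step 12 | (E)-3-[(2R,3R)-2-(4-acetoxyphenyl)-3-({4-[N',N''-bis(tert-butoxycarbonyl)guanidino]butyl}carbamoyl)-2,3-dihydro-1-benzofuran-5-yl]prop-2-enoic acid | OC(=O)/C=C/c1ccc2c(c1)[C@@H](C(=O)NCCCCNC(=NC(=O)OC(C)(C)C)NC(=O)OC(C)(C)C)[C@H](c1ccc(OC(C)=O)cc1)O2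
F5 | step 3 | 1-tert-butoxy-1-(trimethylsilyloxy)-2-[5-bromo-2-(triisopropylsilyloxy)phenyl]ethene | CC(C)(C)OC(O[Si](C)(C)C)=Cc1cc(Br)ccc1O[Si](C(C)C)(C(C)C)C(C)C
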